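All runs were computed with made-up constants; noise was put on by code.

A small charge shows the pattern: the red run, with 0.60 M substrate, holds 36 % intermediate at 1.00 h, and the blue run, with 0.90 M, holds 36 % at 1.00 h.

| flask | substrate | remark | time |
|---|---|---|---|
| grey | 1.2 M | run made earlier |  |
| red | 0.60 M | run made earlier |  |
| blue | 0.90 M | run made earlier |  |
| alder | 1.2 M | a single well-mixed tank run continuously and read at steady state, 3.0 h in it on average |  |
| cedar | 1.2 M | everything together in a closed stirred flask, run for 3.0 h | 3.0 h |

grey run (percent of the substrate charged)

| time / min | intermediate / % | target / % |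
|---|---|---|
| 20.0 | 17 | 0 |
| 40.0 | 30 | 2 |
| 50.0 | 29 | 3 |
| 80.0 | 43 | 3 |
| 90.0 | 48 | 1 |
| 120 | 53 | 4 |

red run (percent of the substrate charged)

| time / h | intermediate / % | target / % |
|---|---|---|
| 0.250 | 11 | 0 |
| 0.417 | 23 | 0 |
| 0.667 | 29 | 1 |
| 1.00 | 36 | 2 |
| 2.00 | 56 | 1 |
| 3.00 | 65 | 7 |

blue run (percent of the substrate charged)

| time / h | intermediate / % | target / % |
|---|---|---|
| 0.500 | 20 | 1 |
| 1.00 | 36 | 1 |
| 1.50 | 48 | 2 |
| 2.00 | 56 | 4 |
| 2.50 | 63 | 2 |
| 3.00 | 65 | 8 |

(readings scatter by 2 percentage points)

- the stated concentrations are those of everything mixed, before any reaction; amounts are the same in each set-up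
- the earlier runs were made in a closed, stirred flask

1. the set-up with the highest amount of intermediate at the outlet or at the end, in percent of the substrate put in ("none" if the first two lie within 2 percentage points) (alder / cedar / none)
2. amount of intermediate at the outlet or at the end, in percent of the substrate put in, alder
3. amount of intermediate at the outlet or at the end, in percent of the substrate put in, cedar

Equal percentages from unequal charges suggest a first-order loss of substrate into intermediate, then a slow step on to target. We read both constants from blue. Intermediate plus target at 3.00 h give a loss constant of 0.436 h⁻¹. Target of 8 %, divided by the midway intermediate 48 % held over that time, gives a using constant of 0.0556 h⁻¹. This one is rough, with a scatter of 2 percentage points on so small a reading.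

Turn the question round. In our two-step reckoning, for alder to win, cedar would have to be read well past its crossing time, the moment in a closed flask when intermediate is made just as fast as it is used, ln(loss constant/using constant)/(loss constant − using constant), the usual peak time of consecutive first-order steps. We get 5.41 h, a rough estimate from blue, which is 1.80 times the 3.0 h of cedar, so we expect intermediate in cedar to be still rising when read. We reckon 66.1 % for cedar and 48.6 % for alder.

The forecast, with constants of its own and so with numbers a little apart from ours, names cedar, with 49 % for alder and 65.5 % for cedar, on the ground that “substrate loss looks first order”. The simulation gives 47.5 % for alder and 60.8 % for cedar, so cedar wins.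

    2 substrate → self-condensation product (k = 0.00160 M⁻¹ min⁻¹)
    substrate → intermediate (k = 0.00880 min⁻¹)
    target → over-reaction product (k = 0.00810 min⁻¹)
    intermediate → target (k = 0.00100 min⁻¹)

In cedar, the turning of 2 substrate into self-condensation product ran early, with half of its turnover up to 3.0 h done by 0.510 h, and by 1.50 h self-condensation product held 14.4 % while substrate stood at 36.6 %. The turning of intermediate into target ran later, reaching that mark at 1.92 h, and at 3.00 h intermediate was still made 2.21 times faster than it was used, each step taken net, ahead of our reckoned crossing at 5.41 h. The same flask as cedar, read at 8.0 h, later than that crossing, holds 56.2 % intermediate, less than cedar's 60.8 %.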